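The numbers of this flask were drawn at random within sensible limits; no experiment stands behind them.

Set the top speed of the supply against the speed at which target is destroyed, and work in powers of ten.

    starting material + partner + by-product → target + 2 by-product (k1 = 1.4 M⁻² h⁻¹, Ea1 = 38.0 kJ mol⁻¹)
    starting material + partner → target + by-product (k2 = 4.8 × 10⁻⁴ M⁻¹ h⁻¹, Ea2 = 71.0 kJ mol⁻¹)
    partner → decomposed reagent (k3 = 0.040 h⁻¹, Ea3 = 76.0 kJ mol⁻¹)
    gas ⇌ partner, rate k4*(csat - [partner]) (k4 = 0.38 h⁻¹, csat = 200 mM)
    starting material + target → side product (k5 = 0.066 M⁻¹ h⁻¹, Ea5 = 58.0 kJ mol⁻¹)
    (constants at −20 °C)
the same everywhere: starting material 1.3 M; gas 200 mM (held); time 2.5 d

| charge | temperature |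
|---|---|
| autumn | −20 °C |
| noon | 5 °C |
- percent here means starting material units held: one side product counts as two
- at the start none of partner is dissolved
- the list of constants is for −20 °C, to be carried to other temperatures by the activation energies
1. which of these there is most of at the end, counted by the starting material in it, autumn (side product / target / starting material)
2. which of these there is most of at the end, counted by the starting material in it, noon (side product / target / starting material)
3. final amount of the leader among these, as a percentage of the starting material charged, in autumn
4. final amount of the leader among these, as a percentage of the starting material charged, in noon

Target forms from dissolved partner, and partner comes from the gas. Target is burned by meeting starting material, which gives side product. I ranked the times of autumn from shortest to longest: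

gas into solution, half-time: 1.82 h
target burned, starting material as charged, half-time: 8.08 h
fill time F: 17.1 h
partner decomposing, half-time: 17.3 h
the run: 60 h

F is my own name for the charge of starting material divided by the top transfer rate of the gas: the shortest time in which one partner per starting material can arrive. Transfer starts up sooner than target burns, so I pictured target forming no faster than gas arrives. The run is longer than F, so the supply had time to deliver the charge's worth.

For autumn I reckoned 1.47 for the burn number Q, the fill time times the rate constant of burning times the charge of starting material. Q sets starting material and target both at the full charge, which they share, so it overstates the burn: with each at half the charge, the burn in autumn peaks at 0.367 times the top transfer rate.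

Warming to noon multiplies the burning constant by 11.9, while the transfer carries no activation energy:

autumn: Q = 1.47, logarithm 0.167
noon: Q = 17.5, logarithm 1.24

At noon the burn half-time falls to 0.679 h, far shorter than F. The same peak at noon is 4.37 times the top transfer rate, above it, while the peak in autumn stays below it. I committed to a close contest in autumn and to side product ahead at noon, and to no percentage.

The forecast went further, stepping by hand from “the gas transfer limit”: target in autumn at 53 %, range 48 % to 58 %, and side product at noon at 86 %, range 81 % to 90 %.

The simulation gave target in autumn at 52.5 %, with side product at 47.3 %, and side product at noon at 86.7 %, both inside the forecast's ranges. At noon the half-life of target by burning read 0.56 d at 1.18 d, short against the run of 2.5 d, and the final target share times Q came to 2.33. In the neighbouring flask at 20 °C, a repeat of noon with Q at 63.0, side product stood at 96.7 %, target at 3.24 %, and the same product came to 2.04.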